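**Plan**

1. Retrosynthesis: the tert-butyl ester C–O bond and the ring-A C4 O–methyl bond are cut first, then the ring-A C1–C2 bond (aldol), then the depside O–acyl bond (phenol plus acylketene). The chain bonds C4–C5 and C6–C7 of the tetradecanoyl unit lead back to 2,2,6-trimethyl-4H-1,3-dioxin-4-one, acetyl chloride and octanoyl chloride. Ring B is cut at its benzylic C–C bond and its C4–O bond, back to 2-methoxy-6-methylbenzoic acid and 1-iodohexane.
2. Enabling feature: ring A has its carboxyl carbon on C1, oxygen on C4 and C6 and the heptyl chain on C2. This is the alternating pattern of a folded tetraketide, so the C1–C2 ring bond can be closed from an open 3,5,7-triketo ester that already carries the ester to ring B.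
3. Forward: ring B is a purchased benzene that is elaborated (lateral alkylation, tert-butyl ester, C–H borylation, oxidation). The chain is built on the dioxinone by two acylations. Thermolysis joins chain and ring-B phenol, ring A is then closed by aldol aromatisation, and methylation and ester cleavage finish.
4. Stereochemistry: the target has no stereocentre and no stereogenic double bond, so nothing has to be set.

Key step: step 9

Remark: the target is achiral, so the question of a single enantiomer does not arise; lithiated forms of a numbered compound (enolates, dianions) are treated as reactive states of that compound and are not numbered.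

**Route**

Step 1
Reactants: 1 2-methoxy-6-methylbenzoic acid; 2 1-iodohexane
Product: 3 2-heptyl-6-methoxybenzoic acid
Conditions: LDA (commercial solution, 2.2 equiv), THF, −78 to 0 °C; then 2 (1.2 equiv), −78 °C to rt; 1 M HCl
Reagents that add atoms: none
Why: Lateral lithiation: the second equivalent of LDA removes a benzylic proton of the lithium carboxylate, and the resulting o-toluate dianion is alkylated at carbon by the primary iodide (SN2), LDA being too hindered to add to the carboxylate or to metalate the ring next to the methoxy group.

Step 2
Reactants: 3 2-heptyl-6-methoxybenzoic acid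
Product: 4 tert-butyl 2-heptyl-6-methoxybenzoate
Conditions: Me2NCH(OtBu)2 (4 equiv), PhMe, 80 °C
Reagents that add atoms: N,N-dimethylformamide di-tert-butyl acetal, CN(C)C(OC(C)(C)C)OC(C)(C)C
Why: Esterification by O-alkylation: the acid protonates the amide acetal and the carboxylate takes the tert-butyl group from the alkoxyiminium ion pair at oxygen, so the 2,6-disubstitution that blocks attack at the acyl carbon does not matter.

Step 3
Reactants: 4 tert-butyl 2-heptyl-6-methoxybenzoate
Product: 5 tert-butyl 2-heptyl-6-methoxy-4-(4,4,5,5-tetramethyl-1,3,2-dioxaborolan-2-yl)benzoate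
Conditions: [Ir(OMe)(cod)]2 (1.5 mol %), dtbpy (3 mol %), B2pin2 (1.0 equiv), THF, 80 °C; filtration through silica
Reagents that add atoms: bis(pinacolato)diboron, CC1(C)OB(OC1(C)C)B1OC(C)(C)C(C)(C)O1
Why: Iridium-catalysed aromatic C–H borylation is sterically controlled: C3–H and C5–H each have an ortho substituent and only C4–H has none, so boron should enter para to the ester, which has no ortho hydrogen of its own to direct to.

Step 4
Reactants: 5 tert-butyl 2-heptyl-6-methoxy-4-(4,4,5,5-tetramethyl-1,3,2-dioxaborolan-2-yl)benzoate
Product: 6 tert-butyl 2-heptyl-4-hydroxy-6-methoxybenzoate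
Conditions: Oxone (1.1 equiv), acetone/H2O, 0 °C to rt, short reaction time; NaHSO3 quench
Reagents that add atoms: potassium peroxymonosulfate (active component of Oxone), [K+].[O-]S(=O)(=O)OO
Why: Oxidation of an arylboronate (ipso-hydroxylation): the peroxide adds to boron, the aryl group migrates from boron to oxygen at the same ring carbon, and the borate is hydrolysed; the tert-butyl ester and the ethers tolerate the brief cold treatment.

Step 5
Reactants: 7 2,2,6-trimethyl-4H-1,3-dioxin-4-one; 8 acetyl chloride
Product: 9 2,2-dimethyl-6-(2-oxopropyl)-4H-1,3-dioxin-4-one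
Conditions: LiHMDS (2.0 equiv), 7 (2.0 equiv), THF, −78 °C; then 8 (1.0 equiv), −78 °C; aq. NH4Cl
Reagents that add atoms: none
Why: Vinylogous Claisen acylation: kinetic deprotonation of the 6-methyl group gives the lithium dienolate, which is acylated at the exocyclic carbon, the second equivalent of dienolate taking up the proton of the more acidic β-keto product.

Step 6
Reactants: 10 octanoyl chloride
Product: 11 N-methoxy-N-methyloctanamide
Conditions: MeNHOMe·HCl (1.1 equiv), Et3N (2.2 equiv), CH2Cl2, 0 °C to rt
Reagents that add atoms: N,O-dimethylhydroxylamine hydrochloride, CNOC.Cl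
Why: N-Acylation of the hydroxylamine by the acid chloride (Weinreb amide formation) provides the acyl donor that stops at the ketone stage in step 7.

Step 7
Reactants: 9 2,2-dimethyl-6-(2-oxopropyl)-4H-1,3-dioxin-4-one; 11 N-methoxy-N-methyloctanamide
Product: 12 6-(2,4-dioxoundecyl)-2,2-dimethyl-4H-1,3-dioxin-4-one
Conditions: LDA (commercial solution, 2.2 equiv), THF, −78 to −40 °C; then 11 (1.0 equiv), −78 to 0 °C; 1 M HCl to pH 3
Reagents that add atoms: none
Why: Claisen-type C-acylation of a dianion (Weinreb ketone synthesis): LDA deprotonates first the doubly activated methylene and then the terminal methyl, the more reactive terminal carbanion adds to the amide, and the chelated tetrahedral adduct survives until the acid quench, so there is neither over-addition nor quenching by the 1,3-diketone product.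

Step 8
Reactants: 12 6-(2,4-dioxoundecyl)-2,2-dimethyl-4H-1,3-dioxin-4-one; 6 tert-butyl 2-heptyl-4-hydroxy-6-methoxybenzoate
Product: 14 tert-butyl 2-heptyl-6-methoxy-4-[(3,5,7-trioxotetradecanoyl)oxy]benzoate, via acylketene 13 (not isolated)
Conditions: 12 (1.3 equiv), 6 (1.0 equiv), PhMe (0.2 M), 110 °C, slow N2 stream, 1–2 h; concentrate, use crude
Reagents that add atoms: none
Why: Thermal retro-hetero-Diels–Alder cleavage of the dioxinone expels acetone and gives the acylketene, to which the phenol O–H adds (acylketene trapping, the usual acetoacetylation of phenols with dioxinones); the phenol has both ortho positions free and is kept concentrated so that addition should outrun intramolecular capture, and sweeping out acetone prevents the reverse cycloaddition.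

Step 9
Reactants: 14 tert-butyl 2-heptyl-6-methoxy-4-[(3,5,7-trioxotetradecanoyl)oxy]benzoate
Product: 16 tert-butyl 2-heptyl-4-[(2-heptyl-4,6-dihydroxybenzoyl)oxy]-6-methoxybenzoate, via cyclic aldol 15 (not isolated)
Conditions: Et3N (2.0 equiv), CH2Cl2, 0 °C to rt; then AcOH (10 equiv), rt to 40 °C
Reagents that add atoms: none
Why: Triethylamine forms the enolate of the C2 methylene, which lies between the aryl ester and the C3 ketone, and this carbon adds to the C7 ketone to give the cyclic aldol 15; E1cB loss of water and enolisation of the C3 and C5 carbonyls then give the aromatic ring, acetic acid completing the dehydration without harming the tert-butyl ester. The closest known reaction is the base-then-acid aldol aromatisation of 3,5,7-triketo alkyl esters obtained by acylketene trapping. Ring A closes in the 6-(enolendo)-exo-trig mode, a favoured closure for a six-membered aldol. The two sp3 centres of 15 are transient and vanish on aromatisation, so no stereocontrol is required. The step needs chemoselectivity for the C2-to-C7 aldol over attack of C6 or of the C5 enol oxygen on the aryl ester carbonyl (Claisen closure or lactonisation, each expelling the ring-B phenoxide); the ketone is the more electrophilic carbonyl toward a carbon nucleophile, the ester carbonyl is deactivated by conjugation with the C2–C3 enol, and a non-chelating amine in an aprotic solvent at low temperature avoids the metal templating and nucleophilic media that favour acyl substitution. Aromatisation is irreversible and draws the reversible aldol forward.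

Step 10
Reactants: 16 tert-butyl 2-heptyl-4-[(2-heptyl-4,6-dihydroxybenzoyl)oxy]-6-methoxybenzoate
Product: 17 tert-butyl 2-heptyl-4-[(2-heptyl-6-hydroxy-4-methoxybenzoyl)oxy]-6-methoxybenzoate
Conditions: MeI (1.1 equiv), K2CO3 (1.1 equiv), acetone, rt
Reagents that add atoms: iodomethane, CI
Why: Williamson ether synthesis under weak base: the 4-hydroxyl, para to the ester carbonyl, is the more acidic and free, whereas the 6-hydroxyl is held in a hydrogen bond to the ester carbonyl and shielded, which is the classical basis of selective 4-O-methylation of 2,4-dihydroxybenzoates.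

Step 11
Reactants: 17 tert-butyl 2-heptyl-4-[(2-heptyl-6-hydroxy-4-methoxybenzoyl)oxy]-6-methoxybenzoate
Product: 18 2-heptyl-4-[(2-heptyl-6-hydroxy-4-methoxybenzoyl)oxy]-6-methoxybenzoic acid
Conditions: TFA/CH2Cl2 (1:4), 0 °C to rt
Reagents that add atoms: none
Why: Acidolysis of a tert-butyl ester (AAL1): protonation and loss of the tert-butyl cation as 2-methylpropene frees the acid, while the doubly ortho-substituted, hydrogen-bonded aryl ester and the methyl ethers are inert to anhydrous TFA.

**Compound list**

1 | 2-methoxy-6-methylbenzoic acid | COc1cccc(C)c1C(=O)O | starting material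
2 | 1-iodohexane | CCCCCCI | starting material
3 | 2-heptyl-6-methoxybenzoic acid | CCCCCCCc1cccc(OC)c1C(=O)O | intermediate
4 | tert-butyl 2-heptyl-6-methoxybenzoate | CCCCCCCc1cccc(OC)c1C(=O)OC(C)(C)C | intermediate
5 | tert-butyl 2-heptyl-6-methoxy-4-(4,4,5,5-tetramethyl-1,3,2-dioxaborolan-2-yl)benzoate | CCCCCCCc1cc(B2OC(C)(C)C(C)(C)O2)cc(OC)c1C(=O)OC(C)(C)C | intermediate
6 | tert-butyl 2-heptyl-4-hydroxy-6-methoxybenzoate | CCCCCCCc1cc(O)cc(OC)c1C(=O)OC(C)(C)C | intermediate
7 | 2,2,6-trimethyl-4H-1,3-dioxin-4-one | CC1=CC(=O)OC(C)(C)O1 | starting material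
8 | acetyl chloride | CC(=O)Cl | starting material
9 | 2,2-dimethyl-6-(2-oxopropyl)-4H-1,3-dioxin-4-one | CC(=O)CC1=CC(=O)OC(C)(C)O1 | intermediate
10 | octanoyl chloride | CCCCCCCC(=O)Cl | starting material
11 | N-methoxy-N-methyloctanamide | CCCCCCCC(=O)N(C)OC | intermediate
12 | 6-(2,4-dioxoundecyl)-2,2-dimethyl-4H-1,3-dioxin-4-one | CCCCCCCC(=O)CC(=O)CC1=CC(=O)OC(C)(C)O1 | intermediate
13 | tetradec-1-ene-1,3,5,7-tetrone (acylketene) | CCCCCCCC(=O)CC(=O)CC(=O)C=C=O | intermediate
14 | tert-butyl 2-heptyl-6-methoxy-4-[(3,5,7-trioxotetradecanoyl)oxy]benzoate | CCCCCCCC(=O)CC(=O)CC(=O)CC(=O)Oc1cc(CCCCCCC)c(C(=O)OC(C)(C)C)c(OC)c1 | intermediate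
15 | tert-butyl 2-heptyl-4-[(2-heptyl-2-hydroxy-4,6-dioxocyclohexane-1-carbonyl)oxy]-6-methoxybenzoate (mixture of diastereomers and enol forms) | CCCCCCCC1(O)CC(=O)CC(=O)C1C(=O)Oc1cc(CCCCCCC)c(C(=O)OC(C)(C)C)c(OC)c1 | intermediate
16 | tert-butyl 2-heptyl-4-[(2-heptyl-4,6-dihydroxybenzoyl)oxy]-6-methoxybenzoate | CCCCCCCc1cc(O)cc(O)c1C(=O)Oc1cc(CCCCCCC)c(C(=O)OC(C)(C)C)c(OC)c1 | intermediate
17 | tert-butyl 2-heptyl-4-[(2-heptyl-6-hydroxy-4-methoxybenzoyl)oxy]-6-methoxybenzoate | CCCCCCCc1cc(OC)cc(O)c1C(=O)Oc1cc(CCCCCCC)c(C(=O)OC(C)(C)C)c(OC)c1 | intermediate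
18 | 2-heptyl-4-[(2-heptyl-6-hydroxy-4-methoxybenzoyl)oxy]-6-methoxybenzoic acid | CCCCCCCc1cc(OC)cc(O)c1C(=O)Oc1cc(CCCCCCC)c(C(=O)O)c(OC)c1 | target

**Summary**

Total step count: 11. Longest linear sequence: 8 steps (steps 1, 2, 3, 4, 8, 9, 10, 11).

Steps most likely to fail:

Step 9. Acyl substitution at the aryl ester carbon, by the C5 enol oxygen or by C6, may outpace the aldol addition, so that the ring-B phenoxide is expelled before ring A closes. The fallback sets out from 12 and performs the same aldol condensation before the ester to ring B exists. Et3N in CH2Cl2 followed by AcOH should aromatise the diketo-dioxinone itself, the dioxinone α-carbon adding to the same ketone while the acyl carbon is locked in the acetonide, to give 5-heptyl-7-hydroxy-2,2-dimethyl-4H-1,3-benzodioxin-4-one F1. MeI and K2CO3 in acetone would methylate its only free hydroxyl to 5-heptyl-7-methoxy-2,2-dimethyl-4H-1,3-benzodioxin-4-one F2. Irradiation of F2 at 300 nm in CH2Cl2 in the presence of phenol 6 (photochemical acylation) expels acetone to the o-quinone ketene 5-heptyl-3-methoxy-6-(oxomethylidene)cyclohexa-2,4-dien-1-one F3, which the phenol captures in the flask. The fallback comes back to the route at 17.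

Step 8. The acylketene may be captured by its own C5 enol oxygen, or the aryl β-keto ester may revert to the ketene at 110 °C, so that material drains into a 4-hydroxy-2-pyranone before it is secured as the aryl ester. The fallback sets out from 12 and separates ketene generation from ester formation. Thermolysis in toluene at 100 °C in a sealed tube with an excess of 2-methylpropane-2-thiol, a far better ketene trap than a phenol, should give S-tert-butyl 3,5,7-trioxotetradecanethioate F4. Silver(I) trifluoroacetate with phenol 6 in THF at room temperature (thiophile-promoted acyl transfer of a β-keto thioester) would then deliver the aryl ester at a temperature at which it cannot revert. The fallback comes back at 14.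

Step 7. Addition of the dianion to the amide may be slow, so that proton transfer from the α-methylene of the amide and O-acylation consume the dianion and 9 is returned. The fallback sets out from 9 and changes the oxidation level of the electrophile. The same dianion (LDA, THF, −78 °C) adds rapidly to octanal in an aldol reaction to give racemic 6-(4-hydroxy-2-oxoundecyl)-2,2-dimethyl-4H-1,3-dioxin-4-one F5. Dess–Martin periodinane (NaHCO3, CH2Cl2, rt) would oxidise the secondary alcohol to the 1,3-diketone, coming back to the route at 12.

**Further compounds**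

F1 | step 9 | 5-heptyl-7-hydroxy-2,2-dimethyl-4H-1,3-benzodioxin-4-one | CCCCCCCc1cc(O)cc2OC(C)(C)OC(=O)c12
F2 | step 9 | 5-heptyl-7-methoxy-2,2-dimethyl-4H-1,3-benzodioxin-4-one | CCCCCCCc1cc(OC)cc2OC(C)(C)OC(=O)c12
F3 | step 9 | 5-heptyl-3-methoxy-6-(oxomethylidene)cyclohexa-2,4-dien-1-one | CCCCCCCC1=CC(OC)=CC(=O)C1=C=O
F4 | step 8 | S-tert-butyl 3,5,7-trioxotetradecanethioate | CCCCCCCC(=O)CC(=O)CC(=O)CC(=O)SC(C)(C)C
F5 | step 7 | 6-(4-hydroxy-2-oxoundecyl)-2,2-dimethyl-4H-1,3-dioxin-4-one (racemic) | CCCCCCCC(O)CC(=O)CC1=CC(=O)OC(C)(C)O1
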